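**Plan**

1. Chain atoms are numbered C1 (ester carbon) to C13 and ring atoms C1′ (carbinol carrying the chain), C2′ (carbinol carrying CH3) to C6′ (CMe2). The retrosynthesis cuts first the C7–C8 single bond in the middle of the hexaene, then C13–C1′ (chain to ring), then the one-carbon alkyne homologation at C9, and on the ester side C2=C3.
2. Enabling feature: the diene C6H=C7(CH3)–C8H=C9H is the formal reductive cross-dimer of two alkynes. These are the methyl-capped internal alkyne C6≡C7 of dienynoate 21 and the terminal alkyne C8≡C9 of dienyne 15. One titanacyclopentadiene (Ti, C6, C7, C8, C9) then fixes the C7–C8 bond and the 6E and 8E geometries together.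
3. Forward order: ring ketone 8 (steps 1–5), then C15 dienyne 15 by acetylide addition, trans-reduction, oxidation, silylation and Colvin homologation (steps 6–10). Dienynoate 21 is made in two steps (11, 12), followed by the union (13) and desilylation (14).
4. Stereocentres: C2′ comes from Sharpless epoxidation of β-cyclogeraniol with D-(−)-diethyl tartrate, carried through a Wharton transposition and ozonolysis into (R)-hydroxy ketone 8. C1′ comes from chelation-controlled axial acetylide addition anti to the two axial α-methyl groups, which gives the trans-diol.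
5. Olefin geometry: 2E from the stabilised Wittig, 4E and 10E from the (E)-enynols 16 and 9, 12E from LiAlH4 trans-hydroalumination, 6E and 8E from the key step.

Key step: step 13

Remark: the (E)-isomers of enynols 9 and 16 are taken as the commercial materials; their geometry is carried unchanged into C10=C11 and C4=C5.

**Step 1**
Reactants: 1 β-cyclocitral
Product: 2 β-cyclogeraniol
Conditions: NaBH4, MeOH, 0 °C
Reagents that add atoms: none
Why: Borohydride 1,2-reduction of the hindered enal should give the allylic alcohol cleanly, because conjugate reduction is blocked by the fully substituted β-carbon.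

**Step 2**
Reactants: 2 β-cyclogeraniol
Product: 3 [(1R,6R)-2,2,6-trimethyl-7-oxabicyclo[4.1.0]heptan-1-yl]methanol
Conditions: Ti(OiPr)4 (10 mol %), D-(−)-diethyl tartrate (12 mol %), t-BuOOH, 4 Å MS, CH2Cl2, −20 °C
Reagents that add atoms: tert-butyl hydroperoxide CC(C)(C)OO
Why: Katsuki–Sharpless asymmetric epoxidation of the tetrasubstituted allylic alcohol, in which the titanium D-(−)-tartrate complex should deliver oxygen to the olefin face opposite to the one L-(+)-tartrate uses in the 2S,3S-epoxygeraniol series, setting the (R) configuration at the methyl-bearing carbon that becomes C2′.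

**Step 3**
Reactants: 3 epoxy alcohol
Product: 4 (1S,6R)-2,2,6-trimethyl-7-oxabicyclo[4.1.0]heptane-1-carbaldehyde
Conditions: TPAP (5 mol %), NMO, 4 Å MS, CH2Cl2, rt
Reagents that add atoms: none
Why: Ley–Griffith oxidation is neutral, so the acid-sensitive tetrasubstituted epoxide should survive, and the neopentyl aldehyde has no α-hydrogen to epimerise.

**Step 4**
Reactants: 4 epoxy aldehyde
Product: 6 (1R)-1,3,3-trimethyl-2-methylidenecyclohexan-1-ol, via epoxy hydrazone 5 (not isolated)
Conditions: N2H4·H2O, AcOH (cat.), MeOH, 0 °C → rt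
Reagents that add atoms: none
Why: Wharton transposition, in which the hydrazone tautomerises with opening of the epoxide C–O bond at the carbon next to C=N to an alkenyl diazene that loses N2, should give the exocyclic methylene and leave the C–O bond at the methyl-bearing carbon, and so its (R) configuration, untouched.

**Step 5**
Reactants: 6 allylic alcohol
Product: 8 (2R)-2-hydroxy-2,6,6-trimethylcyclohexan-1-one, via ozonide 7 (not isolated)
Conditions: O3, CH2Cl2, −78 °C; then Me2S, −78 °C → rt
Reagents that add atoms: ozone [O-][O+]=O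
Why: Ozonolysis with reductive work-up cleaves the 1,1-disubstituted exocyclic alkene to the ketone, and since both α-carbons are quaternary the α-hydroxy ketone cannot enolise or racemise.

**Step 6**
Reactants: 8 (2R)-2-hydroxy-2,6,6-trimethylcyclohexan-1-one; 9 (2E)-3-methylpent-2-en-4-yn-1-ol (2.2 equiv)
Product: 11 (1S,2R)-1-[(3E)-5-hydroxy-3-methylpent-3-en-1-yn-1-yl]-2,6,6-trimethylcyclohexane-1,2-diol, via dilithium salt 10 (not isolated)
Conditions: 9, n-BuLi (4.4 equiv), THF, −78 → 0 °C; then 8, −78 °C → rt; then H2O
Reagents that add atoms: none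
Why: Addition of a lithium acetylide to a non-enolisable ketone, in which the lithium alkoxide of the α-hydroxyl chelates the carbonyl oxygen and so holds that C–O equatorial and the 2-methyl axial on the same side as the axial 6-methyl, should proceed by axial attack anti to both methyl groups and give the trans-diol, setting C1′ by substrate control.

**Step 7**
Reactants: 11 acetylenic triol
Product: 12 (1R,2R)-1-[(1E,3E)-5-hydroxy-3-methylpenta-1,3-dien-1-yl]-2,6,6-trimethylcyclohexane-1,2-diol
Conditions: LiAlH4, THF, 0 → 45 °C; Rochelle salt work-up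
Reagents that add atoms: none
Why: Alkoxide-directed trans-hydroalumination of the propargylic alcohol with LiAlH4 should reduce only the triple bond next to the tertiary carbinol and give the (E)-alkene, the trisubstituted alkene being inert.

**Step 8**
Reactants: 12 dienetriol
Product: 13 (2E,4E)-5-[(1R,2R)-1,2-dihydroxy-2,6,6-trimethylcyclohexyl]-3-methylpenta-2,4-dienal
Conditions: activated MnO2, CH2Cl2, rt, dark
Reagents that add atoms: none
Why: Allylic oxidation with MnO2 should touch only the primary dienylic alcohol, since the two tertiary alcohols cannot be oxidised, and the E,E geometry should be kept in the dark.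

**Step 9**
Reactants: 13 dihydroxy dienal
Product: 14 (2E,4E)-3-methyl-5-[(1R,2R)-2,6,6-trimethyl-1,2-bis(trimethylsilyloxy)cyclohexyl]penta-2,4-dienal
Conditions: TMSOTf (3 equiv), 2,6-lutidine (4 equiv), CH2Cl2, −78 → 0 °C
Reagents that add atoms: trimethylsilyl trifluoromethanesulfonate C[Si](C)(C)OS(=O)(=O)C(F)(F)F
Why: Silylation with a silyl triflate and a hindered pyridine base is the standard way to cap hindered tertiary alcohols, and the electron-poor dienal should disfavour ionisation of the tertiary allylic C–O bond at low temperature.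

**Step 10**
Reactants: 14 bis-silylated dienal
Product: 15 (1R,2R)-1-[(1E,3E)-3-methylhexa-1,3-dien-5-yn-1-yl]-2,6,6-trimethyl-1,2-bis(trimethylsilyloxy)cyclohexane
Conditions: TMSCHN2, n-BuLi, THF, −78 °C; then 14, −78 → 0 °C; then H2O
Reagents that add atoms: (trimethylsilyl)diazomethane C[Si](C)(C)C=[N+]=[N-]
Why: Colvin rearrangement (addition of lithiated (trimethylsilyl)diazomethane, Peterson-type loss of lithium trimethylsilanolate, loss of N2 and 1,2-hydrogen shift of the alkylidene carbene) should give the terminal enyne without the methanol conjugate addition that enals suffer under Ohira–Bestmann conditions.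

**Step 11**
Reactants: 16 (2E)-pent-2-en-4-yn-1-ol
Product: 18 (2E)-hex-2-en-4-yn-1-ol, via dilithium salt 17 (not isolated)
Conditions: n-BuLi (2.1 equiv), THF–DMPU, −78 °C; MeI (1.0 equiv), −78 → 0 °C; then H2O
Reagents that add atoms: iodomethane CI
Why: Alkylation of the alkoxide/acetylide dianion should occur at carbon only, because the acetylide is far more nucleophilic than the lithium alkoxide oxygen towards one equivalent of MeI, and the E-alkene is not touched.

**Step 12**
Reactants: 18 (2E)-hex-2-en-4-yn-1-ol; 19 methyl 2-(triphenyl-λ5-phosphanylidene)propanoate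
Product: 21 methyl (2E,4E)-2-methylocta-2,4-dien-6-ynoate, via enynal 20 (not isolated)
Conditions: activated MnO2, 19 (1.3 equiv), CH2Cl2, rt → 40 °C
Reagents that add atoms: none
Why: Tandem MnO2 oxidation–Wittig olefination traps the volatile, polymerisable enynal as it forms, and the α-methyl stabilised ylide should give the (2E)-trisubstituted enoate.

**Step 13**
Reactants: 21 methyl (2E,4E)-2-methylocta-2,4-dien-6-ynoate; 15 silyl-protected dienyne (1.2 equiv)
Product: 24 methyl (2E,4E,6E,8E,10E,12E)-2,7,11-trimethyl-13-[(1R,2R)-2,6,6-trimethyl-1,2-bis(trimethylsilyloxy)cyclohexyl]trideca-2,4,6,8,10,12-hexaenoate, via titanacyclopropene 22 (not isolated), via titanacyclopentadiene 23 (not isolated)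
Conditions: Ti(OiPr)4 (1.5 equiv), i-PrMgCl (3.0 equiv), 21, Et2O, −78 → −50 °C; then 15, −50 → −30 °C; then H2O/NaHCO3, −40 °C → rt, dark
Reagents that add atoms: none
Why: Proposed new method: (η2-propene)Ti(OiPr)2 made in the flask exchanges propene for the C6≡C7 triple bond of 21 to give titanacyclopropene 22, the terminal triple bond of 15 inserts into its Ti–C7 bond to give titanacyclopentadiene 23 (ring atoms Ti, C6, C7, C8, C9), and water cleaves both Ti–C bonds with retention, so that C7–C8 is formed and H-6 and H-9 end up cis to it, which is the 6E,8E diene. The closest known reaction type is the titanium alkoxide-mediated cross-coupling of a titanium-complexed internal alkyne (a 2-alkynoate or silylalkyne) with a terminal alkyne to a stereodefined 1,3-diene; new here are a conjugated dienynoate as internal partner, a conjugated dienyne as terminal partner and regiocontrol by an ester that acts through a diene. No ring of the product is closed, the transient five-membered titanacycle arises by migratory insertion, and no stereocentre is created; the two new double-bond geometries follow from the cis relation of titanium and the new bond at each former alkyne inside the ring. Cross-selectivity should be secured by complexing the internal alkyne first at −50 °C, where such complexes do not dimerise, and adding afterwards the terminal alkyne, which forms no stable complex of its own. Regioselectivity should be secured by the substrate: Ti–C6 is conjugated with the dienoate (vinylogous titanium ester enolate character) and flanked by the dienyl chain, whereas Ti–C7 carries only CH3 and is the more nucleophilic and less hindered bond, and the terminal alkyne bonds through its unsubstituted CH (C8), which places its dienyl substituent next to titanium. Chemoselectivity against the methyl ester and the silyl ethers rests on the low temperature and on the exact 2:1 ratio of i-PrMgCl to Ti(OiPr)4.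

**Step 14**
Reactants: 24 bis-silyl ether
Product: 25 methyl (2E,4E,6E,8E,10E,12E)-13-[(1R,2R)-1,2-dihydroxy-2,6,6-trimethylcyclohexyl]-2,7,11-trimethyltrideca-2,4,6,8,10,12-hexaenoate
Conditions: TBAF (2.5 equiv), AcOH (2.5 equiv), THF, 0 °C, dark, argon
Reagents that add atoms: none
Why: Fluoride-induced cleavage of the two trimethylsilyl ethers, buffered with acetic acid, should free the diol without exposing the tertiary allylic alcohol on the hexaene to acid or the ester to strong base.

**Compound list**

1 | β-cyclocitral (2,6,6-trimethylcyclohex-1-ene-1-carbaldehyde) | CC1=C(C=O)C(C)(C)CCC1 | starting material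
2 | β-cyclogeraniol ((2,6,6-trimethylcyclohex-1-en-1-yl)methanol) | CC1=C(CO)C(C)(C)CCC1 | intermediate
3 | [(1R,6R)-2,2,6-trimethyl-7-oxabicyclo[4.1.0]heptan-1-yl]methanol | OC[C@]12C(C)(C)CCC[C@@]1(C)O2 | intermediate
4 | (1S,6R)-2,2,6-trimethyl-7-oxabicyclo[4.1.0]heptane-1-carbaldehyde | O=C[C@]12C(C)(C)CCC[C@@]1(C)O2 | intermediate
5 | hydrazone of aldehyde 4, (1R,6R)-1-(hydrazinylidenemethyl)-2,2,6-trimethyl-7-oxabicyclo[4.1.0]heptane | NN=C[C@]12C(C)(C)CCC[C@@]1(C)O2 | intermediate
6 | (1R)-1,3,3-trimethyl-2-methylidenecyclohexan-1-ol | C=C1C(C)(C)CCC[C@@]1(C)O | intermediate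
7 | secondary ozonide of 6, (6R)-6,10,10-trimethyl-1,2,4-trioxaspiro[4.5]decan-6-ol (spiro centre unassigned) | C1OC2(OO1)C(C)(C)CCC[C@@]2(C)O | intermediate
8 | (2R)-2-hydroxy-2,6,6-trimethylcyclohexan-1-one | O=C1C(C)(C)CCC[C@@]1(C)O | intermediate
9 | (2E)-3-methylpent-2-en-4-yn-1-ol | OC/C=C(C)/C#C | starting material
10 | dilithium salt of 9 (lithium alkoxide and lithium acetylide) | [Li]OC/C=C(C)/C#C[Li] | intermediate
11 | (1S,2R)-1-[(3E)-5-hydroxy-3-methylpent-3-en-1-yn-1-yl]-2,6,6-trimethylcyclohexane-1,2-diol (trans-diol) | OC/C=C(C)/C#C[C@@]1(O)C(C)(C)CCC[C@@]1(C)O | intermediate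
12 | (1R,2R)-1-[(1E,3E)-5-hydroxy-3-methylpenta-1,3-dien-1-yl]-2,6,6-trimethylcyclohexane-1,2-diol | OC/C=C(C)/C=C/[C@@]1(O)C(C)(C)CCC[C@@]1(C)O | intermediate
13 | (2E,4E)-5-[(1R,2R)-1,2-dihydroxy-2,6,6-trimethylcyclohexyl]-3-methylpenta-2,4-dienal | O=C/C=C(C)/C=C/[C@@]1(O)C(C)(C)CCC[C@@]1(C)O | intermediate
14 | (2E,4E)-3-methyl-5-[(1R,2R)-2,6,6-trimethyl-1,2-bis(trimethylsilyloxy)cyclohexyl]penta-2,4-dienal | O=C/C=C(C)/C=C/[C@@]1(O[Si](C)(C)C)C(C)(C)CCC[C@@]1(C)O[Si](C)(C)C | intermediate
15 | (1R,2R)-1-[(1E,3E)-3-methylhexa-1,3-dien-5-yn-1-yl]-2,6,6-trimethyl-1,2-bis(trimethylsilyloxy)cyclohexane | C#C/C=C(C)/C=C/[C@@]1(O[Si](C)(C)C)C(C)(C)CCC[C@@]1(C)O[Si](C)(C)C | intermediate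
16 | (2E)-pent-2-en-4-yn-1-ol | OC/C=C/C#C | starting material
17 | dilithium salt of 16 (lithium alkoxide and lithium acetylide) | [Li]OC/C=C/C#C[Li] | intermediate
18 | (2E)-hex-2-en-4-yn-1-ol | OC/C=C/C#CC | intermediate
19 | methyl 2-(triphenyl-λ5-phosphanylidene)propanoate | COC(=O)C(C)=P(c1ccccc1)(c1ccccc1)c1ccccc1 | starting material
20 | (2E)-hex-2-en-4-ynal | O=C/C=C/C#CC | intermediate
21 | methyl (2E,4E)-2-methylocta-2,4-dien-6-ynoate | COC(=O)/C(C)=C/C=C/C#CC | intermediate
22 | titanacyclopropene of 21: Ti(OiPr)2 bridging C6 and C7 of the dienynoate | COC(=O)/C(C)=C/C=C/C1=C(C)[Ti]1(OC(C)C)OC(C)C | intermediate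
23 | titanacyclopentadiene: ring Ti–C6=C7(CH3)–C8H=C9–Ti with Ti(OiPr)2, dienoate chain on C6, silyl-protected ring dienyl chain on C9 | COC(=O)/C(C)=C/C=C/C1=C(C)C=C(/C=C(C)/C=C/[C@@]2(O[Si](C)(C)C)C(C)(C)CCC[C@@]2(C)O[Si](C)(C)C)[Ti]1(OC(C)C)OC(C)C | intermediate
24 | methyl (2E,4E,6E,8E,10E,12E)-2,7,11-trimethyl-13-[(1R,2R)-2,6,6-trimethyl-1,2-bis(trimethylsilyloxy)cyclohexyl]trideca-2,4,6,8,10,12-hexaenoate | COC(=O)/C(C)=C/C=C/C=C(C)/C=C/C=C(C)/C=C/[C@@]1(O[Si](C)(C)C)C(C)(C)CCC[C@@]1(C)O[Si](C)(C)C | intermediate
25 | methyl (2E,4E,6E,8E,10E,12E)-13-[(1R,2R)-1,2-dihydroxy-2,6,6-trimethylcyclohexyl]-2,7,11-trimethyltrideca-2,4,6,8,10,12-hexaenoate | COC(=O)/C(C)=C/C=C/C=C(C)/C=C/C=C(C)/C=C/[C@@]1(O)C(C)(C)CCC[C@@]1(C)O | target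

**Step count**

Total: 14 steps. Longest linear sequence: 12 steps (1 → 25 through steps 1–10, 13 and 14); dienynoate 21 is made in a 2-step branch (steps 11, 12).

**Steps most likely to fail**

1. Step 13 (Proposed new method). What may go wrong: insertion of the terminal alkyne into the wrong Ti–C bond, protonation of the titanacyclopropene by the acetylenic C–H, attack of the low-valent titanium species on the ester, or protonolysis of the C6–Ti bond at a remote carbon of the conjugated system, which would give allenes. The fallback uses known chemistry, sets out from 21 and 15 and returns at 24. Hydrozirconation of 21 with Cp2Zr(H)Cl (THF, rt) should place zirconium on the methyl-bearing carbon by syn addition and give the alkenylzirconocene chloride of 21 F1. Iodinolysis (I2, 0 °C) with retention gives methyl (2E,4E,6E)-7-iodo-2-methylocta-2,4,6-trienoate F2. Hydrozirconation of 15 gives the (E)-trienylzirconocene chloride of 15 F3, which is cross-coupled with F2 under Pd(PPh3)4 catalysis with ZnCl2 as co-catalyst (Negishi coupling) to give 24.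

2. Step 6. What may go wrong: poor facial selectivity if the lithium chelate is not the reacting conformer, so that attack anti to the C2′ oxygen leads to the cis-diol. The fallback makes the trans-diol by stereospecific anti opening of an epoxide, sets out from 2 and returns at 12. Sharpless epoxidation of 2 with L-(+)-diethyl tartrate gives [(1S,6S)-2,2,6-trimethyl-7-oxabicyclo[4.1.0]heptan-1-yl]methanol F4. TPAP/NMO oxidation gives (1R,6S)-2,2,6-trimethyl-7-oxabicyclo[4.1.0]heptane-1-carbaldehyde F5. Horner–Wadsworth–Emmons olefination with triethyl 3-methyl-4-phosphonocrotonate (NaH, THF) gives ethyl (2E,4E)-3-methyl-5-[(1R,6S)-2,2,6-trimethyl-7-oxabicyclo[4.1.0]heptan-1-yl]penta-2,4-dienoate F6. Acid-catalysed hydrolysis (HClO4 cat., THF/H2O, 0 °C) should open the epoxide at the methyl-bearing carbon with inversion, the dienoate disfavouring ionisation at the chain-bearing carbon, and give ethyl (2E,4E)-5-[(1R,2R)-1,2-dihydroxy-2,6,6-trimethylcyclohexyl]-3-methylpenta-2,4-dienoate F7. DIBAL-H reduction of the ester gives 12.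

3. Step 10. What may go wrong: γ-deprotonation of the dienal by the basic lithiated diazo reagent (recovery or 2E→2Z isomerisation of the aldehyde) or attack at the silyl ethers. The fallback is a Corey–Fuchs sequence, sets out from 14 and returns at 15. Dibromo-olefination (CBr4, PPh3, Et3N, CH2Cl2, 0 °C) gives (1R,2R)-1-[(1E,3E)-6,6-dibromo-3-methylhexa-1,3,5-trien-1-yl]-2,6,6-trimethyl-1,2-bis(trimethylsilyloxy)cyclohexane F8. Treatment with n-BuLi (2.1 equiv, THF, −78 °C) and quenching with water gives 15.

**Further compounds**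

F1 | step 13 | alkenylzirconocene chloride of 21 (Cp2ZrCl on the methyl-bearing carbon, 6E) | COC(=O)/C(C)=C/C=C/C=C(\C)[Zr](Cl)(C1C=CC=C1)C1C=CC=C1
F2 | step 13 | methyl (2E,4E,6E)-7-iodo-2-methylocta-2,4,6-trienoate | COC(=O)/C(C)=C/C=C/C=C(\C)I
F3 | step 13 | (E)-trienylzirconocene chloride of 15 (Cp2ZrCl on the former terminal alkyne carbon) | Cl[Zr](C1C=CC=C1)(C1C=CC=C1)/C=C/C=C(C)/C=C/[C@@]1(O[Si](C)(C)C)C(C)(C)CCC[C@@]1(C)O[Si](C)(C)C
F4 | step 6 | [(1S,6S)-2,2,6-trimethyl-7-oxabicyclo[4.1.0]heptan-1-yl]methanol | OC[C@@]12C(C)(C)CCC[C@]1(C)O2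
F5 | step 6 | (1R,6S)-2,2,6-trimethyl-7-oxabicyclo[4.1.0]heptane-1-carbaldehyde | O=C[C@@]12C(C)(C)CCC[C@]1(C)O2
F6 | step 6 | ethyl (2E,4E)-3-methyl-5-[(1R,6S)-2,2,6-trimethyl-7-oxabicyclo[4.1.0]heptan-1-yl]penta-2,4-dienoate | CCOC(=O)/C=C(C)/C=C/[C@@]12C(C)(C)CCC[C@]1(C)O2
F7 | step 6 | ethyl (2E,4E)-5-[(1R,2R)-1,2-dihydroxy-2,6,6-trimethylcyclohexyl]-3-methylpenta-2,4-dienoate | CCOC(=O)/C=C(C)/C=C/[C@@]1(O)C(C)(C)CCC[C@@]1(C)O
F8 | step 10 | (1R,2R)-1-[(1E,3E)-6,6-dibromo-3-methylhexa-1,3,5-trien-1-yl]-2,6,6-trimethyl-1,2-bis(trimethylsilyloxy)cyclohexane | BrC(Br)=C/C=C(C)/C=C/[C@@]1(O[Si](C)(C)C)C(C)(C)CCC[C@@]1(C)O[Si](C)(C)C
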